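## Retrosynthetic overview
1. Target acid ⇒ depside aldehyde by a last-step CHO → CO2H oxidation, so the B-ring acid needs no protecting group.
2. Depside ester C–O ⇒ A-ring acid (2-hydroxy-4-methoxy-6-pentylbenzoic acid) + B-ring phenol (2-heptyl-4-hydroxy-6-methoxybenzaldehyde).
3. B-ring phenol ⇒ para-formylation of 3-heptyl-5-methoxyphenol ⇒ mono-demethylation of 1-heptyl-3,5-dimethoxybenzene.
4. Key C–C bond is aryl–C1' of the heptyl chain. It joins 1-bromo-3,5-dimethoxybenzene and heptanal, two electrophilic carbons. The aldehyde carbon is polarity-reversed as its NH2-hydrazone (a heptyl carbanion equivalent; Ni catalysis, loss of N2).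
5. A-ring acid ⇒ methyl olivetolate (4-O-methylation, saponification). No ring is formed; both benzene rings are bought intact.

Assumption: the SMILES has no stereocentre and no stereogenic double bond, so the target is achiral and nothing has to be set or resolved; methyl olivetolate is taken as a purchasable bulk intermediate of cannabinoid manufacture.

## Route

Step 1
Reactants: 1 1-bromo-3,5-dimethoxybenzene; 2 heptanal
Product: 5 1-heptyl-3,5-dimethoxybenzene, via heptanal hydrazone 3 (not isolated), via benzylic diazene 4 (not isolated)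
Conditions: 2 (2.5 equiv), N2H4·H2O, THF, rt, 1 h; then 1, Ni(cod)2 (10 mol %), PMe3 (40 mol %), LiOt-Bu (2.5 equiv), THF/dioxane, 80 °C, Ar
Reagents that add atoms: hydrazine hydrate, NN.O (its N atoms stand only in 3 and 4 and leave as N2)
Why: Proposed new method: condensation with hydrazine turns the electrophilic carbonyl carbon of 2 into a heptyl-carbanion equivalent (carbonyl umpolung), so that after oxidative addition of 1 to Ni(0) the deprotonated hydrazone binds Ni(II) at nitrogen, shifts to its carbon-bound diaza-allyl form and reductively eliminates to diazene 4, which loses N2 under base through the benzylic anion in a Wolff–Kishner-type collapse and gives the CH2 directly; the closest known reaction type is the Ni(0)/PMe3-catalysed denitrogenative cross-coupling of aryl-aldehyde NH2-hydrazones with aryl halides, and aliphatic NH2-hydrazones are already proven carbanion equivalents in the related Ru-catalysed carbonyl and conjugate additions; the transient stereocentre of 4 is erased.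

Step 2
Reactants: 5 1-heptyl-3,5-dimethoxybenzene
Product: 6 3-heptyl-5-methoxyphenol
Conditions: NaSEt (3 equiv), DMF, 140 °C, 3 h; then 1 M HCl
Reagents that add atoms: none
Why: SN2 demethylation of an aryl methyl ether by thiolate stops cleanly after one cleavage, because the phenoxide formed makes the second OMe a far poorer leaving-group partner (the standard route to orcinol-type monomethyl ethers).

Step 3
Reactants: 6 3-heptyl-5-methoxyphenol
Product: 8 2-heptyl-4-hydroxy-6-methoxybenzaldehyde, via aryl iminium chloride 7 (not isolated)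
Conditions: POCl3 (2 equiv), DMF, 0 °C to rt, 12 h; then ice–water
Reagents that add atoms: N,N-dimethylformamide, CN(C)C=O (formyl carbon); water, O (aldehyde oxygen)
Why: In the Vilsmeier–Haack formylation the non-chelating chloroiminium ion attacks para to the free OH (also ortho to OMe), as in the formylation of 3,5-dimethoxyphenol to 4-hydroxy-2,6-dimethoxybenzaldehyde, and the minor H-bonded ortho-hydroxy isomer is much less polar and is removed by chromatography.

Step 4
Reactants: 9 methyl 2,4-dihydroxy-6-pentylbenzoate (methyl olivetolate)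
Product: 10 methyl 2-hydroxy-4-methoxy-6-pentylbenzoate
Conditions: MeI (1.1 equiv), K2CO3 (1.2 equiv), acetone, reflux
Reagents that add atoms: iodomethane, CI
Why: This Williamson ether synthesis is selective for the 4-OH because the 2-OH is locked in a hydrogen bond to the ester carbonyl and is neither deprotonated nor alkylated with about one equivalent of reagents.

Step 5
Reactants: 10 methyl 2-hydroxy-4-methoxy-6-pentylbenzoate
Product: 11 2-hydroxy-4-methoxy-6-pentylbenzoic acid
Conditions: KOH (10 equiv), DMSO/H2O, 90 °C; then cold 1 M HCl, 0 °C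
Reagents that add atoms: potassium hydroxide, [K+].[OH-] (hydroxide oxygen becomes the acid OH)
Why: BAc2 saponification of the hindered salicylate needs poorly solvated hydroxide in DMSO, as used for other 2-hydroxy-4-methoxy-6-alkylbenzoates; the dianion does not decarboxylate, and cold acidification keeps the free acid intact.

Step 6
Reactants: 11 2-hydroxy-4-methoxy-6-pentylbenzoic acid; 8 2-heptyl-4-hydroxy-6-methoxybenzaldehyde
Product: 13 4-formyl-3-heptyl-5-methoxyphenyl 2-hydroxy-4-methoxy-6-pentylbenzoate, via mixed anhydride 12 (not isolated)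
Conditions: (CF3CO)2O (4 equiv), toluene, 0 °C to rt
Reagents that add atoms: trifluoroacetic anhydride, O=C(OC(=O)C(F)(F)F)C(F)(F)F (its CF3CO group stands only in 12)
Why: Trifluoroacetic mixed-anhydride esterification is the classical depside coupling: the acylium-like 12 overcomes the 2,6-disubstitution of the acid, its own chelated and hindered 2-OH does not compete, 8 has a single OH, and its formyl group blocks ring C-acylation.

Step 7
Reactants: 13 4-formyl-3-heptyl-5-methoxyphenyl 2-hydroxy-4-methoxy-6-pentylbenzoate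
Product: 14 2-heptyl-4-[(2-hydroxy-4-methoxy-6-pentylbenzoyl)oxy]-6-methoxybenzoic acid (target)
Conditions: NaClO2 (3 equiv), NaH2PO4 (4 equiv), 2-methylbut-2-ene (30 equiv), t-BuOH/THF/H2O, 0 °C to rt
Reagents that add atoms: sodium chlorite, [Na+].[O-]Cl=O
Why: The Pinnick oxidation at pH about 4 converts the hindered aryl aldehyde into the acid without touching the aryl ester, and the large excess of alkene removes HOCl before it can chlorinate the phenolic A-ring.

## Compound list
1 | 1-bromo-3,5-dimethoxybenzene | COc1cc(Br)cc(OC)c1 | starting material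
2 | heptanal | CCCCCCC=O | starting material
3 | (E)-heptylidenehydrazine (heptanal hydrazone) | CCCCCC/C=N/N | intermediate
4 | 1-[1-(3,5-dimethoxyphenyl)heptyl]diazene (racemic, transient) | CCCCCCC(N=N)c1cc(OC)cc(OC)c1 | intermediate
5 | 1-heptyl-3,5-dimethoxybenzene | CCCCCCCc1cc(OC)cc(OC)c1 | intermediate
6 | 3-heptyl-5-methoxyphenol | CCCCCCCc1cc(O)cc(OC)c1 | intermediate
7 | (2-heptyl-4-hydroxy-6-methoxybenzylidene)dimethyliminium chloride | CCCCCCCc1cc(O)cc(OC)c1C=[N+](C)C.[Cl-] | intermediate
8 | 2-heptyl-4-hydroxy-6-methoxybenzaldehyde | CCCCCCCc1cc(O)cc(OC)c1C=O | intermediate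
9 | methyl 2,4-dihydroxy-6-pentylbenzoate (methyl olivetolate) | CCCCCc1cc(O)cc(O)c1C(=O)OC | starting material
10 | methyl 2-hydroxy-4-methoxy-6-pentylbenzoate | CCCCCc1cc(OC)cc(O)c1C(=O)OC | intermediate
11 | 2-hydroxy-4-methoxy-6-pentylbenzoic acid | CCCCCc1cc(OC)cc(O)c1C(=O)O | intermediate
12 | 2-hydroxy-4-methoxy-6-pentylbenzoic trifluoroacetic anhydride | CCCCCc1cc(OC)cc(O)c1C(=O)OC(=O)C(F)(F)F | intermediate
13 | 4-formyl-3-heptyl-5-methoxyphenyl 2-hydroxy-4-methoxy-6-pentylbenzoate | CCCCCCCc1cc(OC(=O)c2c(O)cc(OC)cc2CCCCC)cc(OC)c1C=O | intermediate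
14 | 2-heptyl-4-[(2-hydroxy-4-methoxy-6-pentylbenzoyl)oxy]-6-methoxybenzoic acid | CCCCCCCc1cc(OC(=O)c2c(O)cc(OC)cc2CCCCC)cc(OC)c1C(=O)O | target

## Step count and risks
Total step count: 7. Longest linear sequence: 5 (steps 1, 2, 3, 6, 7).

**Step 1 (key coupling).**
- Risk: an aliphatic hydrazone may N-arylate, dimerise to the azine, suffer β-hydride elimination at nickel, or merely reduce the aryl bromide.
- Fallback: it sets out from 2, with 1 as partner, and comes back at 5. It keeps the same bond and the same reversed polarity but uses an isolated acyl anion equivalent.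
- Heptanal 2 is condensed with tert-butylhydrazine hydrochloride/NaOAc to heptanal N-tert-butylhydrazone F1.
- Pd(0)/DPEphos/NaOt-Bu C-arylation of F1 with 1 in toluene at 80 °C gives 1-tert-butyl-2-[1-(3,5-dimethoxyphenyl)heptyl]diazene F2.
- Aqueous acid tautomerises and hydrolyses F2 to 1-(3,5-dimethoxyphenyl)heptan-1-one F3.
- Benzylic hydrogenolysis of F3 (H2, Pd/C, AcOH, cat. HClO4) gives 5.

**Step 3 (regiochemistry of formylation).**
- Risk: attack para to OMe, giving the ortho-hydroxy aldehyde, may take a large share.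
- Fallback: it sets out from 5 and comes back at 8. It replaces regiocontrol by symmetry and chelation control.
- BBr3 in CH2Cl2 converts 5 into 5-heptylresorcinol F4.
- Vilsmeier formylation of F4 gives mainly 2-heptyl-4,6-dihydroxybenzaldehyde F5, because the two sites next to the chain are equivalent.
- BnBr/KHCO3 alkylates only the non-chelated OH of F5 to give 4-(benzyloxy)-2-heptyl-6-hydroxybenzaldehyde F6.
- MeI/K2CO3 in DMF then gives 4-(benzyloxy)-2-heptyl-6-methoxybenzaldehyde F7.
- Brief hydrogenolysis of F7 (H2, Pd/C, EtOAc) releases 8.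

**Step 7 (final oxidation).**
- Risk: the electron-rich, phenolic A-ring may be chlorinated.
- Fallback: it sets out from 8 and comes back at 14. The oxidation is moved ahead of the coupling and the acid is carried as a benzyl ester.
- NaClO2/sulfamic acid oxidises 8 to 2-heptyl-4-hydroxy-6-methoxybenzoic acid F8.
- BnBr/KHCO3 in DMF alkylates only the carboxylate of F8, giving benzyl 2-heptyl-4-hydroxy-6-methoxybenzoate F9.
- Coupling of F9 with 11 through 12 (trifluoroacetic anhydride, toluene) gives benzyl 2-heptyl-4-[(2-hydroxy-4-methoxy-6-pentylbenzoyl)oxy]-6-methoxybenzoate F10.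
- Hydrogenolysis of F10 (H2, Pd/C, EtOAc) gives 14.

## Further compounds
F1 | step 1 | (E)-1-tert-butyl-2-heptylidenehydrazine (heptanal N-tert-butylhydrazone) | CCCCCC/C=N/NC(C)(C)C
F2 | step 1 | 1-tert-butyl-2-[1-(3,5-dimethoxyphenyl)heptyl]diazene (racemic) | CCCCCCC(N=NC(C)(C)C)c1cc(OC)cc(OC)c1
F3 | step 1 | 1-(3,5-dimethoxyphenyl)heptan-1-one | CCCCCCC(=O)c1cc(OC)cc(OC)c1
F4 | step 3 | 5-heptylresorcinol | CCCCCCCc1cc(O)cc(O)c1
F5 | step 3 | 2-heptyl-4,6-dihydroxybenzaldehyde | CCCCCCCc1cc(O)cc(O)c1C=O
F6 | step 3 | 4-(benzyloxy)-2-heptyl-6-hydroxybenzaldehyde | CCCCCCCc1cc(OCc2ccccc2)cc(O)c1C=O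
F7 | step 3 | 4-(benzyloxy)-2-heptyl-6-methoxybenzaldehyde | CCCCCCCc1cc(OCc2ccccc2)cc(OC)c1C=O
F8 | step 7 | 2-heptyl-4-hydroxy-6-methoxybenzoic acid | CCCCCCCc1cc(O)cc(OC)c1C(=O)O
F9 | step 7 | benzyl 2-heptyl-4-hydroxy-6-methoxybenzoate | CCCCCCCc1cc(O)cc(OC)c1C(=O)OCc1ccccc1
F10 | step 7 | benzyl 2-heptyl-4-[(2-hydroxy-4-methoxy-6-pentylbenzoyl)oxy]-6-methoxybenzoate | CCCCCCCc1cc(OC(=O)c2c(O)cc(OC)cc2CCCCC)cc(OC)c1C(=O)OCc1ccccc1
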